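Ring numbering used throughout: C1 = oxirane carbon bearing C7H2O, C2 (OAc), C3 (OBz), C4=C5, C6 = oxirane CH.

**Compound numbers**

- 1 benzyl acetate
- 2 (1S,2R)-3-(acetoxymethyl)cyclohexa-3,5-diene-1,2-diol
- 3 trimethyl orthoacetate
- 4 cyclic orthoacetate of 2 (C7 acetate)
- 5 cyclic orthoacetate, C7 alcohol
- 6 1,6-epoxide of 5 (C7 alcohol)
- 7 benzoyl chloride
- 8 C7 benzoate of 6
- 9 benzoic acid
- 10 acetoxonium benzoate derived from 8 (not isolated)
- 11 target

## Analysis of the target

The target is a 7-oxabicyclo[4.1.0]hept-4-ene: a cyclohexene whose C1–C6 bond is bridged by an oxirane oxygen. It carries a benzoyloxymethyl group (C7) on the fully substituted oxirane carbon C1, an acetate on C2, a benzoate on C3 and the C4=C5 double bond. The four stereocentres C1, C2, C3 and C6 are contiguous and have the (1S,2S,3R,6S) configuration. The C2 acetate is trans to the C3 benzoate and trans to the oxirane oxygen, so the C3 benzoate and the oxirane lie on the same face. The molecule is a vinyl oxirane (C6 is allylic) and an allylic ester (C3) with three esters of two kinds on neighbouring oxygens. Acid can therefore open the oxirane or ionise C3, base can cleave or shift acyl groups, and loss of the C2 and C3 acyloxy groups leads towards aromatisation. The carbon skeleton is simple; the hard parts are the absolute configuration, the trans-2,3-diester beside an anti oxirane, and the placement of the single acetate on the most hindered secondary oxygen (C2, next to the quaternary C1) while C3 and C7 carry benzoates. The plan rests on one feature: C1 to C7 are the seven carbons of a benzyl ester, and C2 and C3 are the ortho and meta carbons of a monosubstituted benzene, the two positions that an arene dioxygenase hydroxylates. The diene that is left supplies C1=C6 for the oxirane and C4=C5 as it stands.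

## Retrosynthetic reasoning

**C3–O bond of the C3 benzoate (11 to 8 and 9).** The last bond cut is the bond from C3 to the benzoate oxygen, not an acyl C–O bond. If a free trans-2,3-diol were acylated, the acetate would have to go selectively to the more hindered C2 hydroxyl, with acyl migration always possible. Instead the cis-2,3-dioxygen pattern stays tied up as the cyclic orthoacetate 8. Loss of its methoxy group gives the acetoxonium ion 10, whose two ring C–O bonds differ sharply: C3–O is allylic to C4=C5, C2–O sits beside the quaternary oxirane carbon. Benzoic acid 9 is both the acid that ionises 8 and the nucleophile. Attack at C3 from the face opposite the dioxolanylium ring inverts C3 and leaves the two-carbon unit on the C2 oxygen as the acetate. The forward step must choose C3 over C2 and over C5 (allylic transposition) and must spare the vinyl oxirane.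

**C7–O acyl bond (8 to 6 and 7).** The C7 benzoate is removed to the primary alcohol 6 and benzoyl chloride 7. This acylation is placed after the epoxidation because the free C7 hydroxyl is needed to steer the oxidant.

**Oxirane C1–O and C6–O bonds (6 to 5).** The oxirane is removed to the dienol 5. The diene has two candidate double bonds, and an acyloxymethyl group on C1 would lower the nucleophilicity of C1=C6 towards a peracid to about that of the disubstituted C4=C5 bond. In 5, C1=C6 is the double bond of an allylic alcohol, so a vanadium-catalysed, hydroxyl-directed epoxidation selects it. The cis-fused dioxolane covers one face, so oxygen should arrive anti to it, which is the face the target requires (oxirane trans to the C2 oxygen).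

**C7 acetate (5 to 4).** The C7 hydroxyl is traced back to the acetate 4 by transesterification under basic conditions, which an orthoester tolerates. The acetate is present only because it makes the arene an acceptable enzyme substrate.

**Dioxolane C–O bonds (4 to 2 and 3).** The orthoester is removed to the cis-diol 2 and trimethyl orthoacetate 3. An orthoacetate is chosen over an isopropylidene acetal because it does three jobs. It stabilises the aromatisation-prone diene diol, shields one face for the epoxidation, and is the latent acetate and leaving group of the last step.

**C2–O and C3–O bonds (2 to 1).** Both carbinol C–O bonds are cut at once, which restores the aromatic ring of benzyl acetate 1. The forward reaction is an aerobic enzymatic cis-dihydroxylation. It must hydroxylate the 2,3-bond beside the substituent, on one enantiotopic face, and stop at the diene diol. C2 emerges with the spatial arrangement of the target and C3 with the opposite one, which is what the inversion in the last step needs.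

## Alternatives that were turned down

**Alternative 1:** sulfonium ylide epoxy-annulation.
- Disconnection: the C1–C6 bond and the C6–O bond of the oxirane are cut together. This leads to the open-chain (Z)-allylic sulfonium salt A2, with the ketone at C1, silyl ethers on the C2, C3 and C7 oxygens and the sulfonium group on C6.
- Forward key step: a base forms the ylide at C6, the ylide carbon adds to the C1 ketone to close the carbocycle, and the C1 alkoxide displaces the sulfide from C6 to close the oxirane, giving the tris-silyl ether A1.
- For: one step makes a C–C bond, a C–O bond, both rings and the C1 and C6 stereocentres, without biocatalysis. In bonds and rings formed it is stronger than the enzymatic step, which closes no ring.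
- Against:
  - The ketone of A2 has an acidic C2–H with a silyloxy group on C3 in the β position, so the base can enolise, epimerise C2 or eliminate.
  - An allylic sulfonium ylide can also undergo [2,3]-sigmatropic shift or react through its γ-carbon (C4).
  - The face of the ketone attacked, and so the relation of the oxirane to the C2 oxygen, depends only on 1,2-induction from C2, for which Felkin-type and chelation models point in opposite directions.
  - A2, with two stereocentres and a Z-alkene, is itself a multistep preparation.
  - A1 carries three identical silyl ethers, so the C2 acetate and the C3 and C7 benzoates would have to be placed by selective acylation of a triol beside an oxirane.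
- Comparison: the chosen route needs six steps from 1, takes absolute configuration from the enzyme and places the three acyl groups by mechanism.

**Alternative 2:** furan–bromopropiolate Diels–Alder.
- Disconnection: the C2–C3 and C1–C6 bonds are cut, giving furan A4 and methyl 3-bromopropiolate A5.
- Forward key step: [4+2] cycloaddition gives the 7-oxanorbornadiene A3, in which the ester carbon is the future C7, the bromine marks C2 and the bridging oxygen is meant to remain on C3.
- For: both ring C–C bonds form in one thermal step from two cheap reagents, and the reaction scales without fermentation equipment. On cost and throughput of the first step it is at least as strong as the enzymatic step.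
- Against:
  - A3 is racemic, so a resolution must be added.
  - The cycloaddition sets no stereocentre in its final form.
  - A long sequence must follow: exchange of the vinylic bromide for the C2 oxygen, reduction of the ester to the C7 alcohol, opening of the oxygen bridge at C6 without aromatisation (7-oxanorbornadienes give phenols with acid), introduction of a new oxirane oxygen at C1 and C6 on the correct face, and differentiated acylation. Each has its own regio- or stereochemical problem, and the count should exceed a dozen steps.
- Comparison: the chosen first step gives an enantiopure compound that already has the C2 and C3 oxygens at the right oxidation level and the diene needed for the rest.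

**Alternative 3:** alkenyl iodide to aldehyde closure.
- Disconnection: the C3–C4 bond is cut. This leads to the oxirane A7, which carries the C3 aldehyde beside the C2 acetate on C1 and a (Z)-iodoalkene (C4=C5) on C6.
- Forward key step: a Nozaki–Hiyama–Kishi closure, with divalent chromium and a nickel co-catalyst, turns the C4–I bond into a carbon–metal bond that adds to the aldehyde. This closes the cyclohexene and creates C3 in the alcohol A6, one benzoylation from the target.
- For: the closure is chemoselective for the aldehyde beside esters, six-membered allylic alcohols form well this way, and the end-game is a single simple acylation. On late-stage simplicity it is stronger than the chosen route, whose last step is among its riskiest.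
- Against:
  - A7 has three stereocentres, including the quaternary C1, that must be built in an open chain.
  - Its α-acetoxy aldehyde can enolise with the oxirane C1–O bond in the β position, so epimerisation at C2 and eliminative oxirane opening threaten both its preparation and the closure.
  - C3 is formed by carbonyl addition with only modest facial bias, and only the 2,3-trans isomer is useful.
  - The metal alkoxide formed next to the C2 acetate invites 2-to-3 acyl transfer.
- Comparison: the chosen route derives C3 from an enzyme-set centre by stereospecific inversion and reaches 11 in six steps. It gives up convergence in exchange.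

Key step: step 1

Remark: the orthoester carbon of 4, 5, 6 and 8 forms as a mixture of two epimers and is left undefined in names and SMILES, because both epimers give the same cation 10.

Remark: the toluene dioxygenase is assumed to be used as whole cells of the recombinant strain E. coli JM109(pDTG601), which lacks the diol dehydrogenase.

Remark: the change of the C2 descriptor from R in 2 and 4 to S in 6, 8 and 11 reflects a change in substituent priorities, not an inversion.

## Route

Step 1
Reactants: 1 benzyl acetate
Product: 2 (1S,2R)-3-(acetoxymethyl)cyclohexa-3,5-diene-1,2-diol
Conditions: E. coli JM109(pDTG601) whole cells expressing toluene dioxygenase (IPTG-induced), air, glucose feed, mineral salts medium, pH 7, 30 °C; EtOAc extraction, trace Et3N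
Reagents that add atoms: dioxygen, O=O
Why: Toluene dioxygenase is a three-component Rieske non-haem iron system in which NADH-derived electrons pass through a reductase and a ferredoxin to the oxygenase, whose mononuclear divalent iron binds O2 side-on next to the bound arene. The reduced iron–dioxygen species transfers both oxygen atoms to the same face of the C2=C3 bond, so the C2–O and C3–O bonds form suprafacially and the cis-diol results with C4=C5 and C6=C1 left as a conjugated diene; no ring is closed. The closest known reaction type is the cis-dihydroxylation of toluene and other monosubstituted benzenes by this enzyme, benzyl acetate being a documented substrate. Both new stereocentres are controlled by the protein alone: the substituent is held in the pocket that takes the methyl group of toluene, which directs attack to the ortho and meta carbons and exposes one enantiotopic face, giving the (1S,2R) series that corresponds to the toluene-derived diol. The step needs regioselectivity for the 2,3-bond, a single enantiomer and no further oxidation; the small uncharged acetoxymethyl group secures the first two, and the host lacks the dehydrogenase that would rearomatise the diol to a catechol. The ester must survive host esterases, which short contact time and prompt extraction favour. Isolation at pH 7 or above with a trace of Et3N avoids acid-catalysed dehydration to phenols.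

Step 2
Reactants: 2 (1S,2R)-3-(acetoxymethyl)cyclohexa-3,5-diene-1,2-diol; 3 trimethyl orthoacetate
Product: 4 [(3aR,7aS)-2-methoxy-2-methyl-3a,7a-dihydro-1,3-benzodioxol-4-yl]methyl acetate
Conditions: MeC(OMe)3 (1.5 equiv), PPTS (cat.), CH2Cl2, 0 °C to rt; then Et3N
Reagents that add atoms: trimethyl orthoacetate 3, CC(OC)(OC)OC
Why: Acid-catalysed transorthoesterification of a cis-1,2-diol gives the five-membered cyclic orthoester under the mild conditions that serve for acetal protection of such diene diols. The two carbinol centres are untouched, and the product is no longer prone to dehydration.

Step 3
Reactants: 4 [(3aR,7aS)-2-methoxy-2-methyl-3a,7a-dihydro-1,3-benzodioxol-4-yl]methyl acetate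
Product: 5 [(3aR,7aS)-2-methoxy-2-methyl-3a,7a-dihydro-1,3-benzodioxol-4-yl]methanol
Conditions: K2CO3 (cat.), MeOH, 0 °C
Reagents that add atoms: none
Why: Base-catalysed transesterification removes the primary allylic acetate as methyl acetate. Orthoesters are stable to base, and methoxy exchange at the orthoester carbon is degenerate.

Step 4
Reactants: 5 [(3aR,7aS)-2-methoxy-2-methyl-3a,7a-dihydro-1,3-benzodioxol-4-yl]methanol
Product: 6 [(1S,2S,3S,6S)-2,3-(1-methoxyethylidenedioxy)-7-oxabicyclo[4.1.0]hept-4-en-1-yl]methanol
Conditions: VO(acac)2 (5 mol%), tBuOOH (anhydrous, in decane), 2,6-lutidine (cat.), CH2Cl2, 0 °C to rt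
Reagents that add atoms: tert-butyl hydroperoxide, CC(C)(C)OO
Why: Hydroxyl-directed vanadium-catalysed epoxidation: the C7 alkoxide binds pentavalent vanadium and the bound alkyl peroxide is delivered only to the allylic C1=C6 bond, leaving C4=C5 untouched. The cis-fused dioxolane shields its own face, so the oxirane (C1 and C6, necessarily cis-fused) should form on the opposite face, trans to the C2 oxygen.

Step 5
Reactants: 6 [(1S,2S,3S,6S)-2,3-(1-methoxyethylidenedioxy)-7-oxabicyclo[4.1.0]hept-4-en-1-yl]methanol; 7 benzoyl chloride
Product: 8 [(1S,2S,3S,6S)-2,3-(1-methoxyethylidenedioxy)-7-oxabicyclo[4.1.0]hept-4-en-1-yl]methyl benzoate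
Conditions: BzCl, pyridine, CH2Cl2, 0 °C
Reagents that add atoms: benzoyl chloride 7, O=C(Cl)c1ccccc1
Why: Standard acylation of a primary alcohol with an acid chloride and pyridine. The conditions are basic and non-nucleophilic, so the orthoester and the vinyl oxirane should survive and no alkoxide is formed that could trigger a Payne rearrangement.

Step 6
Reactants: 8 [(1S,2S,3S,6S)-2,3-(1-methoxyethylidenedioxy)-7-oxabicyclo[4.1.0]hept-4-en-1-yl]methyl benzoate; 9 benzoic acid
Product: 11 [(1S,2S,3R,6S)-2-acetoxy-3-(benzoyloxy)-7-oxabicyclo[4.1.0]hept-4-en-1-yl]methyl benzoate (target), via acetoxonium benzoate ion pair 10 (not isolated)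
Conditions: PhCO2H (3 equiv), 5 Å MS, toluene, 80 °C
Reagents that add atoms: benzoic acid 9, OC(=O)c1ccccc1
Why: Benzoic acid protonates the methoxy group of the orthoester, and loss of methanol (taken up by the sieves) gives the 1,3-dioxolan-2-ylium ion 10. Benzoate then opens it as in the second stage of a Prévost reaction, by backside attack at the allylic C3, since C2 is non-allylic and flanked by the quaternary C1. C3 is thereby inverted to give the trans diester, and the former orthoester carbon remains on the C2 oxygen as the acetate with C2 untouched.

## Compound list

1 | benzyl acetate | CC(=O)OCc1ccccc1 | starting material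
2 | (1S,2R)-3-(acetoxymethyl)cyclohexa-3,5-diene-1,2-diol | O[C@H]1[C@@H](O)C=CC=C1COC(C)=O | intermediate
3 | trimethyl orthoacetate | CC(OC)(OC)OC | starting material
4 | [(3aR,7aS)-2-methoxy-2-methyl-3a,7a-dihydro-1,3-benzodioxol-4-yl]methyl acetate (both epimers at the orthoester carbon) | COC1(C)O[C@H]2[C@@H](O1)C=CC=C2COC(C)=O | intermediate
5 | [(3aR,7aS)-2-methoxy-2-methyl-3a,7a-dihydro-1,3-benzodioxol-4-yl]methanol (both epimers at the orthoester carbon) | COC1(C)O[C@H]2[C@@H](O1)C=CC=C2CO | intermediate
6 | [(1S,2S,3S,6S)-2,3-(1-methoxyethylidenedioxy)-7-oxabicyclo[4.1.0]hept-4-en-1-yl]methanol (oxirane trans to the dioxolane; both epimers at the orthoester carbon) | COC1(C)O[C@H]2[C@@H](O1)C=C[C@@H]3O[C@@]32CO | intermediate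
7 | benzoyl chloride | O=C(Cl)c1ccccc1 | starting material
8 | [(1S,2S,3S,6S)-2,3-(1-methoxyethylidenedioxy)-7-oxabicyclo[4.1.0]hept-4-en-1-yl]methyl benzoate (both epimers at the orthoester carbon) | COC1(C)O[C@H]2[C@@H](O1)C=C[C@@H]3O[C@@]32COC(=O)c1ccccc1 | intermediate
9 | benzoic acid | OC(=O)c1ccccc1 | starting material
10 | acetoxonium benzoate ion pair: 2-methyl-1,3-dioxolan-2-ylium cation fused at C2 and C3 of the epoxy cyclohexene, with benzoate as counter-ion | CC1=[O+][C@H]2[C@@H](O1)C=C[C@@H]3O[C@@]32COC(=O)c1ccccc1.[O-]C(=O)c1ccccc1 | intermediate (not isolated)
11 | [(1S,2S,3R,6S)-2-acetoxy-3-(benzoyloxy)-7-oxabicyclo[4.1.0]hept-4-en-1-yl]methyl benzoate | CC(=O)O[C@H]1[C@H](OC(=O)c2ccccc2)C=C[C@@H]2O[C@@]21COC(=O)c1ccccc1 | target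

## Step count and least certain steps

Total number of steps: 6. Longest linear sequence: 6 steps (1 to 11).

**Step 1 (key step).**
- What may go wrong: hydrolysis of the acetate by esterases of the host in competition with oxygenation; low conversion because the ester is sparingly soluble and toxic to the cells; dehydration of the diene diol to phenols during isolation.
- Fallback: the C1–C7 bond is made by cross-coupling instead of being carried through the enzyme. The fallback sets out from 3 and the commercially available (1S,2S)-3-bromocyclohexa-3,5-diene-1,2-diol F1. These are converted as in step 2 (PPTS cat., CH2Cl2) into (3aS,7aS)-4-bromo-2-methoxy-2-methyl-3a,7a-dihydro-1,3-benzodioxole F2. A Stille hydroxymethylation of its alkenyl bromide with Bu3SnCH2OH and Pd(PPh3)4 (zerovalent palladium; toluene, 90 °C) should give 5, where the route is rejoined; 2 and 4 are bypassed.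

**Step 6.**
- What may go wrong: opening of the vinyl oxirane at C6 by benzoic acid; attack of benzoate at C5 with allylic transposition; return of the ion pair without substitution; capture of the cation by adventitious water, giving cis hydroxy acetates.
- Fallback: C3 is activated as an oxyphosphonium ion instead. The fallback sets out from 8. Mild hydrolysis of the orthoester (PPTS cat., wet THF, 0 °C) should give [(1S,2S,3S,6S)-2-acetoxy-3-hydroxy-7-oxabicyclo[4.1.0]hept-4-en-1-yl]methyl benzoate F3 together with its acyl-shift isomer [(1R,2S,3S,6S)-3-acetoxy-2-hydroxy-7-oxabicyclo[4.1.0]hept-4-en-1-yl]methyl benzoate F4. A Mitsunobu reaction with 9 (PPh3, DIAD, THF, 0 °C) should esterify only the allylic C3 hydroxyl of F3, with inversion, and give 11 directly. Direct displacement and participation of the neighbouring acetate lead to the same C3-inverted product. The hindered, non-allylic alcohol F4 should remain and can be re-equilibrated with F3 by 1,2-acyl shift (cat. Et3N) and recycled.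

**Step 4.**
- What may go wrong: delivery of oxygen to the face syn to the dioxolane if the vanadium also binds a dioxolane oxygen; Lewis-acid opening of the orthoester or of the new vinyl oxirane.
- Fallback: a metal-free epoxidation whose face is set by steric shielding alone. The fallback sets out from 5. Benzoylation with 7 (pyridine, CH2Cl2, 0 °C) gives [(3aR,7aS)-2-methoxy-2-methyl-3a,7a-dihydro-1,3-benzodioxol-4-yl]methyl benzoate F5. Treatment with mCPBA in CH2Cl2 over aqueous NaHCO3 at 0 °C should then epoxidise anti to the dioxolane and give 8, where the route is rejoined. The price is regioselectivity: the C4=C5 epoxide is expected as a by-product, because the acyloxymethyl group lowers the reactivity of C1=C6, and must be separated.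

## Further compounds

F1 | step 1 | (1S,2S)-3-bromocyclohexa-3,5-diene-1,2-diol | O[C@H]1[C@@H](O)C=CC=C1Br
F2 | step 1 | (3aS,7aS)-4-bromo-2-methoxy-2-methyl-3a,7a-dihydro-1,3-benzodioxole (both epimers at the orthoester carbon) | COC1(C)O[C@H]2[C@@H](O1)C=CC=C2Br
F3 | step 6 | [(1S,2S,3S,6S)-2-acetoxy-3-hydroxy-7-oxabicyclo[4.1.0]hept-4-en-1-yl]methyl benzoate | CC(=O)O[C@H]1[C@@H](O)C=C[C@@H]2O[C@@]21COC(=O)c1ccccc1
F4 | step 6 | [(1R,2S,3S,6S)-3-acetoxy-2-hydroxy-7-oxabicyclo[4.1.0]hept-4-en-1-yl]methyl benzoate | O[C@H]1[C@@H](OC(C)=O)C=C[C@@H]2O[C@@]21COC(=O)c1ccccc1
F5 | step 4 | [(3aR,7aS)-2-methoxy-2-methyl-3a,7a-dihydro-1,3-benzodioxol-4-yl]methyl benzoate (both epimers at the orthoester carbon) | COC1(C)O[C@H]2[C@@H](O1)C=CC=C2COC(=O)c1ccccc1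
A1 | alternative 1 | 2,3-bis(tert-butyldimethylsilyloxy)-1-[(tert-butyldimethylsilyloxy)methyl]-7-oxabicyclo[4.1.0]hept-4-ene with the configuration of the target | CC(C)(C)[Si](C)(C)O[C@H]1[C@H](O[Si](C)(C)C(C)(C)C)C=C[C@@H]2O[C@@]21CO[Si](C)(C)C(C)(C)C
A2 | alternative 1 | (Z)-[4,5,7-tris(tert-butyldimethylsilyloxy)-6-oxohept-2-en-1-yl]dimethylsulfonium tetrafluoroborate with the C2 and C3 configuration of the target | CC(C)(C)[Si](C)(C)OCC(=O)[C@@H](O[Si](C)(C)C(C)(C)C)[C@H](O[Si](C)(C)C(C)(C)C)/C=C\C[S+](C)C.F[B-](F)(F)F
A3 | alternative 2 | methyl 3-bromo-7-oxabicyclo[2.2.1]hepta-2,5-diene-2-carboxylate (formed as the racemate; one enantiomer drawn) | COC(=O)C1=C(Br)[C@H]2C=C[C@@H]1O2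
A4 | alternative 2 | furan | c1ccoc1
A5 | alternative 2 | methyl 3-bromopropiolate | COC(=O)C#CBr
A6 | alternative 3 | [(1S,2S,3R,6S)-2-acetoxy-3-hydroxy-7-oxabicyclo[4.1.0]hept-4-en-1-yl]methyl benzoate (C3 alcohol of the target) | CC(=O)O[C@H]1[C@H](O)C=C[C@@H]2O[C@@]21COC(=O)c1ccccc1
A7 | alternative 3 | oxirane bearing on C1 the benzoyloxymethyl group and the 1-acetoxy-2-oxoethyl group (C2, C3) and on C6 the (Z)-2-iodoethenyl group, with the configuration of the target | CC(=O)O[C@@H](C=O)[C@@]1(COC(=O)c2ccccc2)O[C@H]1/C=C\I
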